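**Plan**

- Retrosynthesis: the two benzyl C–O bonds are cut first, then the ring-A C1–C6 bond (aldol retron), then the depside O–C(=O) bond (phenol + acylketene). This leaves a ring-B phenol and a diketo-dioxinone.
- Enabling feature: ring A carries the ester carbon on C1, OH on C2 and C4, and propyl on C6. This is the folded form of a 3,5,7-trioxodecanoate (chain C2/C3/C5/C7 become ring C1/C2/C4/C6).
- Forward: ring B is bought as divarinic acid and oxygenated at C3 (ortho-formylation, O-methylation, Baeyer–Villiger). The C10 chain is built on 2,2,6-trimethyldioxinone by two C-acylations.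
- The chain is attached to the ring-B 3-OH as an unhindered acylketene. Ring A is then closed on the finished ester, and one hydrogenolysis releases the target.
- Stereochemistry: the target has no stereocentre or other stereogenic element, so nothing has to be set or preserved.

Key step: step 8

Remark on the chemistry: the target is achiral, so "single enantiomer" means the compound itself. Divarinic acid (1) and N-methoxy-N-methylbutanamide (11) are taken as purchasable. The cyclisation loses one molecule of water, not two.

**Route**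

Step 1
Reactants: 1 2,4-dihydroxy-6-propylbenzoic acid (divarinic acid)
Product: 2 benzyl 4-(benzyloxy)-2-hydroxy-6-propylbenzoate
Conditions: BnBr (2.1 equiv), K2CO3, DMF, rt
Reagents that add atoms: benzyl bromide, BrCc1ccccc1
Why: Carboxylate O-alkylation and Williamson etherification should take the acid and the free 4-OH, while the 2-OH stays because it is hydrogen-bonded to the ester carbonyl; room temperature keeps the β-resorcylic acid from decarboxylating before it is esterified.

Step 2
Reactants: 2 benzyl 4-(benzyloxy)-2-hydroxy-6-propylbenzoate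
Product: 4 benzyl 4-(benzyloxy)-3-formyl-2-hydroxy-6-propylbenzoate, via salicyl alcohol 3 (not isolated)
Conditions: (CH2O)n, MgCl2, Et3N, MeCN, reflux; aq HCl work-up
Reagents that add atoms: paraformaldehyde (reacts as formaldehyde), C=O
Why: In the magnesium-mediated ortho-formylation of phenols (Casnati–Skattebøl) the magnesium phenoxide of 2 delivers formaldehyde through a six-membered transition state to C3, the only free ortho carbon, and salicyl alcohol 3 is oxidised in situ by a second formaldehyde through an Oppenauer-type hydride transfer, so C5 should not be attacked.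

Step 3
Reactants: 4 benzyl 4-(benzyloxy)-3-formyl-2-hydroxy-6-propylbenzoate
Product: 5 benzyl 4-(benzyloxy)-3-formyl-2-methoxy-6-propylbenzoate
Conditions: MeI, K2CO3, DMF, 40 °C
Reagents that add atoms: iodomethane, CI
Why: Williamson methylation of the only remaining phenol, made acidic by its two flanking carbonyl groups, with a polar aprotic solvent and gentle warming to overcome chelation and hindrance.

Step 4
Reactants: 5 benzyl 4-(benzyloxy)-3-formyl-2-methoxy-6-propylbenzoate
Product: 7 benzyl 4-(benzyloxy)-3-hydroxy-2-methoxy-6-propylbenzoate, via aryl formate 6 (not isolated)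
Conditions: mCPBA, CH2Cl2, 0 °C → rt; then Et3N (cat.), MeOH, rt
Reagents that add atoms: mCPBA, O=C(OO)c1cccc(Cl)c1
Why: Baeyer–Villiger (Dakin-type) oxidation, in which the aryl group of the electron-rich, di-ortho-alkoxy benzaldehyde migrates in the Criegee adduct in preference to hydride, and aryl formate 6 is then methanolysed under conditions too mild for the doubly ortho-substituted benzyl ester.

Step 5
Reactants: 8 2,2,6-trimethyl-4H-1,3-dioxin-4-one; 9 acetyl chloride
Product: 10 2,2-dimethyl-6-(2-oxopropyl)-4H-1,3-dioxin-4-one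
Conditions: LiHMDS (1 equiv per 8), THF, −78 °C; AcCl (0.5 equiv), −78 °C; aq NH4Cl
Reagents that add atoms: none
Why: Kinetic γ-deprotonation gives the lithium dienolate of the vinylogous ester, which is C-acylated at the exocyclic γ-carbon by the acid chloride (vinylogous Claisen-type acylation); the second equivalent of dienolate takes the proton of the more acidic β-keto product and is recovered as 8.

Step 6
Reactants: 10 2,2-dimethyl-6-(2-oxopropyl)-4H-1,3-dioxin-4-one; 11 N-methoxy-N-methylbutanamide
Product: 12 6-(2,4-dioxoheptyl)-2,2-dimethyl-4H-1,3-dioxin-4-one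
Conditions: LDA (2.2 equiv), THF, −78 °C; 11, −78 → −20 °C; aq NH4Cl
Reagents that add atoms: none
Why: Double deprotonation gives the dianion of the β-keto-dioxinone, which reacts at its terminal, more basic methyl carbon with the Weinreb amide (Claisen-type acylation of a 1,3-dicarbonyl dianion); the chelated tetrahedral adduct masks the new ketone until quench, so a second acylation should not occur.

Step 7
Reactants: 12 6-(2,4-dioxoheptyl)-2,2-dimethyl-4H-1,3-dioxin-4-one (1.3 equiv); 7 benzyl 4-(benzyloxy)-3-hydroxy-2-methoxy-6-propylbenzoate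
Product: 14 benzyl 4-(benzyloxy)-2-methoxy-6-propyl-3-[(3,5,7-trioxodecanoyl)oxy]benzoate, via acylketene 13 (not isolated)
Conditions: PhMe (0.5 M in 7), 110 °C, N2 sweep; concentrate and use crude
Reagents that add atoms: none
Why: Thermal retro-hetero-Diels–Alder fragmentation of the dioxinone releases acetone and acylketene 13, whose unhindered sp carbon adds the O–H of the hindered ring-B phenol through a six-centre transition state (acylketene trapping), and the neutral aprotic medium should leave the labile aryl triketo ester intact.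

Step 8
Reactants: 14 benzyl 4-(benzyloxy)-2-methoxy-6-propyl-3-[(3,5,7-trioxodecanoyl)oxy]benzoate
Product: 16 benzyl 4-(benzyloxy)-3-[(2,4-dihydroxy-6-propylbenzoyl)oxy]-2-methoxy-6-propylbenzoate, via cyclic aldol adduct 15 (not isolated)
Conditions: Et3N/AcOH (1:1 buffer), CH2Cl2, 0 °C → rt; then TFA, rt
Reagents that add atoms: none
Why: The buffer reversibly deprotonates the enolised triketo ester, and the C2 carbon (activated by the aryl ester and the C3 ketone) adds to the C7 ketone; β-hydroxy diketone 15 then loses one molecule of water and tautomerises twice to the resorcinol, so the chain C2–C7 bond (ring-A C1–C6) is the only skeletal bond formed. The closest known reaction type is the biomimetic aldol aromatisation of 3,5,7-triketo esters to resorcylates, as practised after acylketene trapping of diketo-dioxinones. The six-membered ring closes in a 6-(enolendo)-exo-trig mode. No stereocentre results, because both transient sp3 centres of 15 become aromatic carbons. The step needs C2→C7 aldol closure to beat C6→C1 Claisen closure and O-lactonisation or E1cB expulsion of the ring-B phenoxide. A weakly basic, non-nucleophilic buffer in an alcohol-free aprotic solvent is chosen for this, helped by the electron-rich, doubly ortho-substituted ring-B phenoxide being a comparatively poor leaving group, and TFA completes the dehydration without touching the aryl or benzyl esters.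

Step 9
Reactants: 16 benzyl 4-(benzyloxy)-3-[(2,4-dihydroxy-6-propylbenzoyl)oxy]-2-methoxy-6-propylbenzoate
Product: 17 3-[(2,4-dihydroxy-6-propylbenzoyl)oxy]-4-hydroxy-2-methoxy-6-propylbenzoic acid (target)
Conditions: H2 (1 atm), 10% Pd/C, EtOAc, rt
Reagents that add atoms: none
Why: Catalytic hydrogenolysis cleaves the benzyl ether and benzyl ester C–O bonds in one operation under neutral conditions, which should neither reduce nor transesterify the depside ester nor give the freed catechol mono-ester a base with which to migrate its acyl group.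

**Compound list**

1 | 2,4-dihydroxy-6-propylbenzoic acid (divarinic acid) | CCCc1cc(O)cc(O)c1C(=O)O | starting material
2 | benzyl 4-(benzyloxy)-2-hydroxy-6-propylbenzoate | CCCc1cc(OCc2ccccc2)cc(O)c1C(=O)OCc1ccccc1 | intermediate
3 | benzyl 4-(benzyloxy)-2-hydroxy-3-(hydroxymethyl)-6-propylbenzoate (salicyl alcohol, formed as its magnesium salt) | CCCc1cc(OCc2ccccc2)c(CO)c(O)c1C(=O)OCc1ccccc1 | intermediate (not isolated)
4 | benzyl 4-(benzyloxy)-3-formyl-2-hydroxy-6-propylbenzoate | CCCc1cc(OCc2ccccc2)c(C=O)c(O)c1C(=O)OCc1ccccc1 | intermediate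
5 | benzyl 4-(benzyloxy)-3-formyl-2-methoxy-6-propylbenzoate | CCCc1cc(OCc2ccccc2)c(C=O)c(OC)c1C(=O)OCc1ccccc1 | intermediate
6 | benzyl 4-(benzyloxy)-3-(formyloxy)-2-methoxy-6-propylbenzoate (aryl formate) | CCCc1cc(OCc2ccccc2)c(OC=O)c(OC)c1C(=O)OCc1ccccc1 | intermediate (not isolated)
7 | benzyl 4-(benzyloxy)-3-hydroxy-2-methoxy-6-propylbenzoate | CCCc1cc(OCc2ccccc2)c(O)c(OC)c1C(=O)OCc1ccccc1 | intermediate
8 | 2,2,6-trimethyl-4H-1,3-dioxin-4-one | CC1=CC(=O)OC(C)(C)O1 | starting material
9 | acetyl chloride | CC(=O)Cl | starting material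
10 | 2,2-dimethyl-6-(2-oxopropyl)-4H-1,3-dioxin-4-one | CC(=O)CC1=CC(=O)OC(C)(C)O1 | intermediate
11 | N-methoxy-N-methylbutanamide | CCCC(=O)N(C)OC | starting material
12 | 6-(2,4-dioxoheptyl)-2,2-dimethyl-4H-1,3-dioxin-4-one | CCCC(=O)CC(=O)CC1=CC(=O)OC(C)(C)O1 | intermediate
13 | 3,5,7-trioxodec-1-en-1-one (acylketene) | CCCC(=O)CC(=O)CC(=O)C=C=O | intermediate (not isolated)
14 | benzyl 4-(benzyloxy)-2-methoxy-6-propyl-3-[(3,5,7-trioxodecanoyl)oxy]benzoate | CCCC(=O)CC(=O)CC(=O)CC(=O)Oc1c(OCc2ccccc2)cc(CCC)c(C(=O)OCc2ccccc2)c1OC | intermediate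
15 | benzyl 4-(benzyloxy)-3-[(2-hydroxy-4,6-dioxo-2-propylcyclohexane-1-carbonyl)oxy]-2-methoxy-6-propylbenzoate (cyclic aldol adduct, mixture of diastereomers and tautomers) | CCCC1(O)CC(=O)CC(=O)C1C(=O)Oc1c(OCc2ccccc2)cc(CCC)c(C(=O)OCc2ccccc2)c1OC | intermediate (not isolated)
16 | benzyl 4-(benzyloxy)-3-[(2,4-dihydroxy-6-propylbenzoyl)oxy]-2-methoxy-6-propylbenzoate | CCCc1cc(O)cc(O)c1C(=O)Oc1c(OCc2ccccc2)cc(CCC)c(C(=O)OCc2ccccc2)c1OC | intermediate
17 | 3-[(2,4-dihydroxy-6-propylbenzoyl)oxy]-4-hydroxy-2-methoxy-6-propylbenzoic acid | CCCc1cc(O)cc(O)c1C(=O)Oc1c(O)cc(CCC)c(C(=O)O)c1OC | target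

**Step count**

Total: 9 steps. Longest linear sequence: 7 steps (steps 1, 2, 3, 4, 7, 8, 9); steps 5 and 6 form the convergent branch.

**Steps most likely to fail**

1. Step 8. The ring-B phenoxide may be expelled before the aldol closure, either by attack of the C5 enol oxygen on the ester carbonyl (pyranone formation) or by E1cB collapse of the C2 enolate to the acylketene. Fallback, setting out from 12 and returning at 17: the same C2→C7 aldol aromatisation would be run on the dioxinone itself, where the acyl oxygen is an acetal oxygen and not a phenoxide leaving group. Et3N in CH2Cl2 should convert 12 into 7-hydroxy-2,2-dimethyl-5-propyl-4H-1,3-benzodioxin-4-one F1. Benzylation (BnBr, K2CO3, DMF) would give 7-(benzyloxy)-2,2-dimethyl-5-propyl-4H-1,3-benzodioxin-4-one F2. Irradiation of F2 at 300 nm in CH2Cl2 with phenol 7 should expel acetone to give 3-(benzyloxy)-6-(oxomethylidene)-5-propylcyclohexa-2,4-dien-1-one F3, which 7 would capture as benzyl 4-(benzyloxy)-3-{[4-(benzyloxy)-2-hydroxy-6-propylbenzoyl]oxy}-2-methoxy-6-propylbenzoate F4. Hydrogenolysis (H2, Pd/C, EtOAc) of the three benzyl groups would then give 17.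

2. Step 7. Intramolecular capture of the acylketene by its own enol oxygen (pyranone formation) may outrun intermolecular capture by the doubly ortho-substituted phenol. Fallback, setting out from 1 and 7 and returning at 17: the depside bond would be made by classical acylation with ring A already aromatic. Exhaustive benzylation of 1 (excess BnBr, K2CO3, DMF, 60 °C) would give benzyl 2,4-bis(benzyloxy)-6-propylbenzoate F5. Saponification (KOH, aq DMSO, 80 °C) would give 2,4-bis(benzyloxy)-6-propylbenzoic acid F6. Trifluoroacetic anhydride in toluene would convert F6 into 2,4-bis(benzyloxy)-6-propylbenzoic trifluoroacetic anhydride F7, which should acylate 7 to benzyl 4-(benzyloxy)-3-{[2,4-bis(benzyloxy)-6-propylbenzoyl]oxy}-2-methoxy-6-propylbenzoate F8. Hydrogenolysis of the four benzyl groups would give 17.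

3. Step 2. Chelation of magnesium by the salicylate may make formaldehyde delivery sluggish, and the salicyl alcohol may condense with a second arene instead of being oxidised. Fallback, setting out from 1 and returning at 4: the order of benzylation and formylation would be reversed, so that the formyl group enters by Lewis-acid electrophilic substitution of a free resorcinol. Esterification of the acid alone (BnBr 1 equiv, KHCO3, DMF) would give benzyl 2,4-dihydroxy-6-propylbenzoate F9. Rieche formylation (Cl2CHOMe, TiCl4, CH2Cl2, −78 → 0 °C) should place the aldehyde mainly between the two hydroxyls, giving benzyl 3-formyl-2,4-dihydroxy-6-propylbenzoate F10 after separation from the 5-formyl isomer. Benzylation of the 4-OH (BnBr 1 equiv, K2CO3, acetone), with the 2-OH held between two carbonyl groups, would return to 4.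

**Further compounds**

F1 | step 8 | 7-hydroxy-2,2-dimethyl-5-propyl-4H-1,3-benzodioxin-4-one | CCCc1cc(O)cc2OC(C)(C)OC(=O)c12
F2 | step 8 | 7-(benzyloxy)-2,2-dimethyl-5-propyl-4H-1,3-benzodioxin-4-one | CCCc1cc(OCc3ccccc3)cc2OC(C)(C)OC(=O)c12
F3 | step 8 | 3-(benzyloxy)-6-(oxomethylidene)-5-propylcyclohexa-2,4-dien-1-one | CCCC1=CC(OCc2ccccc2)=CC(=O)C1=C=O
F4 | step 8 | benzyl 4-(benzyloxy)-3-{[4-(benzyloxy)-2-hydroxy-6-propylbenzoyl]oxy}-2-methoxy-6-propylbenzoate | CCCc1cc(OCc2ccccc2)cc(O)c1C(=O)Oc1c(OCc2ccccc2)cc(CCC)c(C(=O)OCc2ccccc2)c1OC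
F5 | step 7 | benzyl 2,4-bis(benzyloxy)-6-propylbenzoate | CCCc1cc(OCc2ccccc2)cc(OCc2ccccc2)c1C(=O)OCc1ccccc1
F6 | step 7 | 2,4-bis(benzyloxy)-6-propylbenzoic acid | CCCc1cc(OCc2ccccc2)cc(OCc2ccccc2)c1C(=O)O
F7 | step 7 | 2,4-bis(benzyloxy)-6-propylbenzoic trifluoroacetic anhydride | CCCc1cc(OCc2ccccc2)cc(OCc2ccccc2)c1C(=O)OC(=O)C(F)(F)F
F8 | step 7 | benzyl 4-(benzyloxy)-3-{[2,4-bis(benzyloxy)-6-propylbenzoyl]oxy}-2-methoxy-6-propylbenzoate | CCCc1cc(OCc2ccccc2)cc(OCc2ccccc2)c1C(=O)Oc1c(OCc2ccccc2)cc(CCC)c(C(=O)OCc2ccccc2)c1OC
F9 | step 2 | benzyl 2,4-dihydroxy-6-propylbenzoate | CCCc1cc(O)cc(O)c1C(=O)OCc1ccccc1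
F10 | step 2 | benzyl 3-formyl-2,4-dihydroxy-6-propylbenzoate | CCCc1cc(O)c(C=O)c(O)c1C(=O)OCc1ccccc1
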